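**Strategy.** Ring C, the terminal orsellinic acid unit, is not acylated as a phenol but grown onto the finished ring A–ring B acyl group. Its C1 carboxyl flanked by C2–OH and C6–CH3, with O4 holding the depside ester, maps onto a 1-silyloxy-3-aroyloxycyclohexa-1,3-diene and benzyl but-2-ynoate. One thermal operation (cycloaddition, then loss of ethylene) forms C1–C2 and C5–C6, aromatises ring C and delivers O2, O4 and the carboxyl in three different masked forms. The diene is the enol ester obtained by O-acylating the cross-conjugated enolate of 3-silyloxycyclohexenone with the benzyl-protected ring A–ring B acid chloride.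

Key step: step 13

Assumption: the target has no stereocentre, so no stereocontrol is needed; 3,4,5-trimethoxytoluene, 2,4-dihydroxy-6-methylbenzaldehyde, cyclohexane-1,3-dione and but-2-ynoic acid are taken as purchasable. Ring A is built from a symmetric arene so that the position of its carboxyl carbon is unambiguous, and ring B enters as an aldehyde that serves as a latent carboxyl group.

**Step 1**
Reactants: 1 3,4,5-trimethoxytoluene
Product: 3 2,3,4-trimethoxy-6-methylbenzaldehyde, via aryl iminium chloride 2 (not isolated)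
Conditions: POCl3, DMF, 0 → 75 °C; then H2O
Reagents that add atoms: N,N-dimethylformamide, CN(C)C=O; water, O
Why: Vilsmeier–Haack formylation of an electron-rich arene; the two open ring positions of the symmetric substrate are equivalent, so the formyl carbon can only enter between the methyl group and a methoxy group.

**Step 2**
Reactants: 3 2,3,4-trimethoxy-6-methylbenzaldehyde
Product: 4 2,3,4-trihydroxy-6-methylbenzaldehyde
Conditions: BBr3 (4 equiv), CH2Cl2, −78 °C → rt; then H2O; under argon
Reagents that add atoms: none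
Why: Exhaustive Lewis-acid O-demethylation of aryl methyl ethers with BBr3 is routine and should leave the aryl aldehyde intact after aqueous quench.

**Step 3**
Reactants: 4 2,3,4-trihydroxy-6-methylbenzaldehyde
Product: 5 4-(benzyloxy)-2,3-dihydroxy-6-methylbenzaldehyde
Conditions: BnBr (1.0 equiv), NaHCO3, DMF, 40 °C, argon
Reagents that add atoms: benzyl bromide, BrCc1ccccc1
Why: Site-selective Williamson etherification: under NaHCO3 only the 4-OH, para to the formyl group and the most acidic, is ionised, while the 2-OH is held in a hydrogen bond to the carbonyl and the 3-OH is a less acidic meta phenol, as known for 2,3,4-trihydroxybenzaldehyde.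

**Step 4**
Reactants: 5 4-(benzyloxy)-2,3-dihydroxy-6-methylbenzaldehyde
Product: 6 4-(benzyloxy)-2,3-dimethoxy-6-methylbenzaldehyde
Conditions: MeI (excess), K2CO3, DMF, 40 °C
Reagents that add atoms: iodomethane, CI
Why: Williamson O-methylation of the two remaining phenols under stronger base and excess electrophile; no other site in the molecule can be alkylated.

**Step 5**
Reactants: 6 4-(benzyloxy)-2,3-dimethoxy-6-methylbenzaldehyde
Product: 7 4-(benzyloxy)-2,3-dimethoxy-6-methylbenzoic acid
Conditions: NaClO2, NaH2PO4, 2-methylbut-2-ene, t-BuOH/THF/H2O, rt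
Reagents that add atoms: sodium chlorite, [Na+].[O-]Cl=O
Why: Pinnick oxidation converts even di-ortho-substituted, electron-rich benzaldehydes into benzoic acids, and the alkene scavenger removes HOCl before it can chlorinate the ring.

**Step 6**
Reactants: 7 4-(benzyloxy)-2,3-dimethoxy-6-methylbenzoic acid; 8 2,4-dihydroxy-6-methylbenzaldehyde
Product: 10 4-formyl-3-hydroxy-5-methylphenyl 4-(benzyloxy)-2,3-dimethoxy-6-methylbenzoate, via mixed trifluoroacetic anhydride 9 (not isolated)
Conditions: (CF3CO)2O, toluene, rt; then aq. NaHCO3 wash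
Reagents that add atoms: none
Why: Trifluoroacetic-anhydride-mediated depside esterification: the hindered, electron-rich acid is activated as its acylium-like mixed anhydride and should be captured by the free 4-OH of ring B, the 2-OH being deactivated by its hydrogen bond to the formyl group.

**Step 7**
Reactants: 10 4-formyl-3-hydroxy-5-methylphenyl 4-(benzyloxy)-2,3-dimethoxy-6-methylbenzoate
Product: 11 3-(benzyloxy)-4-formyl-5-methylphenyl 4-(benzyloxy)-2,3-dimethoxy-6-methylbenzoate
Conditions: BnBr, K2CO3, DMF, rt
Reagents that add atoms: benzyl bromide, BrCc1ccccc1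
Why: Williamson benzylation of the remaining chelated phenol; the depside ester is shielded by the two ortho substituents of ring A and should survive anhydrous carbonate at room temperature.

**Step 8**
Reactants: 11 3-(benzyloxy)-4-formyl-5-methylphenyl 4-(benzyloxy)-2,3-dimethoxy-6-methylbenzoate
Product: 12 2-(benzyloxy)-4-{[4-(benzyloxy)-2,3-dimethoxy-6-methylbenzoyl]oxy}-6-methylbenzoic acid
Conditions: NaClO2, NaH2PO4, 2-methylbut-2-ene, t-BuOH/THF/H2O, rt
Reagents that add atoms: sodium chlorite, [Na+].[O-]Cl=O
Why: Pinnick oxidation unmasks the ring B carboxyl from the aldehyde at about pH 4, conditions under which aryl esters and benzyl ethers are inert.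

**Step 9**
Reactants: 12 2-(benzyloxy)-4-{[4-(benzyloxy)-2,3-dimethoxy-6-methylbenzoyl]oxy}-6-methylbenzoic acid
Product: 13 2-(benzyloxy)-4-{[4-(benzyloxy)-2,3-dimethoxy-6-methylbenzoyl]oxy}-6-methylbenzoyl chloride
Conditions: (COCl)2, DMF (cat.), CH2Cl2, 0 °C → rt; evaporate, use crude
Reagents that add atoms: oxalyl chloride, ClC(=O)C(Cl)=O
Why: Standard acid chloride formation through the catalytic chloroiminium species under anhydrous conditions that aryl esters and benzyl ethers tolerate.

**Step 10**
Reactants: 14 cyclohexane-1,3-dione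
Product: 15 3-[(tert-butyldimethylsilyl)oxy]cyclohex-2-en-1-one
Conditions: t-BuMe2SiCl, Et3N, CH2Cl2, 0 °C → rt; distil
Reagents that add atoms: tert-butyldimethylsilyl chloride, CC(C)(C)[Si](C)(C)Cl
Why: O-silylation of the enol form of a 1,3-diketone gives the vinylogous silyl ester, and the bulky silyl group makes it isolable.

**Step 11**
Reactants: 15 3-[(tert-butyldimethylsilyl)oxy]cyclohex-2-en-1-one (1.3 equiv); 13 2-(benzyloxy)-4-{[4-(benzyloxy)-2,3-dimethoxy-6-methylbenzoyl]oxy}-6-methylbenzoyl chloride
Product: 17 5-[(tert-butyldimethylsilyl)oxy]cyclohexa-1,5-dien-1-yl 2-(benzyloxy)-4-{[4-(benzyloxy)-2,3-dimethoxy-6-methylbenzoyl]oxy}-6-methylbenzoate, via lithium dienolate 16 (not isolated)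
Conditions: lithium diisopropylamide (LiN(CHMe2)2, 1.2 equiv), THF, −78 °C; DMPU; then 13 (1.0 equiv), −78 → −20 °C; pH 7 buffer work-up, Et3N-deactivated silica
Reagents that add atoms: none
Why: Kinetic deprotonation of a 3-oxygenated cyclohexenone occurs at C6 (the alpha-prime position), and the cross-conjugated enolate, made more ionic by DMPU, should be acylated at oxygen by the hard, di-ortho-substituted aroyl chloride (enolate O-acylation to an enol ester), which places the acyloxy group on the internal diene carbon.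

**Step 12**
Reactants: 18 but-2-ynoic acid
Product: 19 benzyl but-2-ynoate
Conditions: BnBr, KHCO3, DMF, rt
Reagents that add atoms: benzyl bromide, BrCc1ccccc1
Why: SN2 alkylation of the carboxylate under weak base should give the benzyl ester without isomerising the ynoate to an allenoate.

**Step 13**
Reactants: 17 5-[(tert-butyldimethylsilyl)oxy]cyclohexa-1,5-dien-1-yl 2-(benzyloxy)-4-{[4-(benzyloxy)-2,3-dimethoxy-6-methylbenzoyl]oxy}-6-methylbenzoate; 19 benzyl but-2-ynoate (5 equiv)
Product: 21 benzyl 4-{[2-(benzyloxy)-4-{[4-(benzyloxy)-2,3-dimethoxy-6-methylbenzoyl]oxy}-6-methylbenzoyl]oxy}-2-[(tert-butyldimethylsilyl)oxy]-6-methylbenzoate, via bicyclo[2.2.2]octadiene adduct 20 (not isolated)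
Conditions: neat in 19, BHT (cat.), 160 °C, sealed tube, argon; excess 19 removed by bulb-to-bulb distillation
Reagents that add atoms: none
Why: This is an Alder–Rickert sequence: a concerted, suprafacial [4+2] cycloaddition of the electron-rich diene to the ynoate gives bicyclo[2.2.2]octa-2,5-diene 20, which at the reaction temperature undergoes retro-[4+2] loss of its saturated two-carbon bridge as ethylene, driven by aromatisation. The closest known reaction type is the synthesis of resorcylate esters from 1,3-dioxygenated cyclohexa-1,3-dienes and acetylenic esters. Ring C is closed by the intermolecular cycloaddition itself, both ring bonds (C1–C2 and C5–C6) being made in the same event, and is aromatised by the cycloreversion. No stereocentre remains, because the two bridgehead centres of racemic 20 are destroyed when ethylene leaves. The step needs a single orientation of the unsymmetrical ynoate, and the polarisation of the diene should secure it: the CH terminus next to the acyloxy carbon is the electron-rich end (enol-ester beta-carbon, vinylogous to the silyloxy oxygen) and pairs with the electrophilic, methyl-bearing beta-carbon, so that the silyloxy carbon joins the ester-bearing alpha-carbon. Ethylene is the only fragment that can be expelled, since the other two bridges are the newly formed double bonds.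

**Step 14**
Reactants: 21 benzyl 4-{[2-(benzyloxy)-4-{[4-(benzyloxy)-2,3-dimethoxy-6-methylbenzoyl]oxy}-6-methylbenzoyl]oxy}-2-[(tert-butyldimethylsilyl)oxy]-6-methylbenzoate
Product: 22 benzyl 4-{[2-(benzyloxy)-4-{[4-(benzyloxy)-2,3-dimethoxy-6-methylbenzoyl]oxy}-6-methylbenzoyl]oxy}-2-hydroxy-6-methylbenzoate
Conditions: HF·pyridine, THF, 0 °C → rt
Reagents that add atoms: none
Why: Fluoride cleavage of the aryl silyl ether under buffered, weakly acidic conditions generates no free phenoxide and should therefore cause neither acyl migration nor cleavage of the depside esters.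

**Step 15**
Reactants: 22 benzyl 4-{[2-(benzyloxy)-4-{[4-(benzyloxy)-2,3-dimethoxy-6-methylbenzoyl]oxy}-6-methylbenzoyl]oxy}-2-hydroxy-6-methylbenzoate
Product: 23 4-{[2-hydroxy-4-{[4-hydroxy-2,3-dimethoxy-6-methylbenzoyl]oxy}-6-methylbenzoyl]oxy}-2-hydroxy-6-methylbenzoic acid (target)
Conditions: H2 (1 atm), 10% Pd/C, EtOAc, rt
Reagents that add atoms: none
Why: Catalytic hydrogenolysis should remove the two benzyl ethers and the benzyl ester in one neutral operation, and the aryl ester links of the depside are not hydrogenolysed.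

**Compound list**

1 | 3,4,5-trimethoxytoluene | COc1cc(C)cc(OC)c1OC | starting material
2 | N,N-dimethyl-(2,3,4-trimethoxy-6-methylbenzylidene)iminium chloride | COc1cc(C)c(C=[N+](C)C)c(OC)c1OC.[Cl-] | intermediate
3 | 2,3,4-trimethoxy-6-methylbenzaldehyde | COc1cc(C)c(C=O)c(OC)c1OC | intermediate
4 | 2,3,4-trihydroxy-6-methylbenzaldehyde | Cc1cc(O)c(O)c(O)c1C=O | intermediate
5 | 4-(benzyloxy)-2,3-dihydroxy-6-methylbenzaldehyde | Cc1cc(OCc2ccccc2)c(O)c(O)c1C=O | intermediate
6 | 4-(benzyloxy)-2,3-dimethoxy-6-methylbenzaldehyde | COc1c(OCc2ccccc2)cc(C)c(C=O)c1OC | intermediate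
7 | 4-(benzyloxy)-2,3-dimethoxy-6-methylbenzoic acid (ring A acid) | COc1c(OCc2ccccc2)cc(C)c(C(=O)O)c1OC | intermediate
8 | 2,4-dihydroxy-6-methylbenzaldehyde | Cc1cc(O)cc(O)c1C=O | starting material
9 | 4-(benzyloxy)-2,3-dimethoxy-6-methylbenzoic trifluoroacetic anhydride | COc1c(OCc2ccccc2)cc(C)c(C(=O)OC(=O)C(F)(F)F)c1OC | intermediate
10 | 4-formyl-3-hydroxy-5-methylphenyl 4-(benzyloxy)-2,3-dimethoxy-6-methylbenzoate | COc1c(OCc2ccccc2)cc(C)c(C(=O)Oc2cc(C)c(C=O)c(O)c2)c1OC | intermediate
11 | 3-(benzyloxy)-4-formyl-5-methylphenyl 4-(benzyloxy)-2,3-dimethoxy-6-methylbenzoate | COc1c(OCc2ccccc2)cc(C)c(C(=O)Oc2cc(C)c(C=O)c(OCc3ccccc3)c2)c1OC | intermediate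
12 | 2-(benzyloxy)-4-{[4-(benzyloxy)-2,3-dimethoxy-6-methylbenzoyl]oxy}-6-methylbenzoic acid (ring A–ring B acid) | COc1c(OCc2ccccc2)cc(C)c(C(=O)Oc2cc(C)c(C(=O)O)c(OCc3ccccc3)c2)c1OC | intermediate
13 | 2-(benzyloxy)-4-{[4-(benzyloxy)-2,3-dimethoxy-6-methylbenzoyl]oxy}-6-methylbenzoyl chloride | COc1c(OCc2ccccc2)cc(C)c(C(=O)Oc2cc(C)c(C(=O)Cl)c(OCc3ccccc3)c2)c1OC | intermediate
14 | cyclohexane-1,3-dione | O=C1CCCC(=O)C1 | starting material
15 | 3-[(tert-butyldimethylsilyl)oxy]cyclohex-2-en-1-one | CC(C)(C)[Si](C)(C)OC1=CC(=O)CCC1 | intermediate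
16 | lithium 5-[(tert-butyldimethylsilyl)oxy]cyclohexa-1,5-dien-1-olate | [Li+].[O-]C1=CCCC(O[Si](C)(C)C(C)(C)C)=C1 | intermediate
17 | 5-[(tert-butyldimethylsilyl)oxy]cyclohexa-1,5-dien-1-yl 2-(benzyloxy)-4-{[4-(benzyloxy)-2,3-dimethoxy-6-methylbenzoyl]oxy}-6-methylbenzoate (the 1-silyloxy-3-aroyloxycyclohexa-1,3-diene) | CC(C)(C)[Si](C)(C)OC1=CC(OC(=O)c2c(C)cc(OC(=O)c3c(C)cc(OCc4ccccc4)c(OC)c3OC)cc2OCc2ccccc2)=CCC1 | intermediate
18 | but-2-ynoic acid | CC#CC(=O)O | starting material
19 | benzyl but-2-ynoate | CC#CC(=O)OCc1ccccc1 | intermediate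
20 | benzyl 5-{[2-(benzyloxy)-4-{[4-(benzyloxy)-2,3-dimethoxy-6-methylbenzoyl]oxy}-6-methylbenzoyl]oxy}-1-[(tert-butyldimethylsilyl)oxy]-3-methylbicyclo[2.2.2]octa-2,5-diene-2-carboxylate (racemic) | CC(C)(C)[Si](C)(C)OC12CCC(C(C)=C1C(=O)OCc1ccccc1)C(OC(=O)c1c(C)cc(OC(=O)c3c(C)cc(OCc4ccccc4)c(OC)c3OC)cc1OCc1ccccc1)=C2 | intermediate
21 | benzyl 4-{[2-(benzyloxy)-4-{[4-(benzyloxy)-2,3-dimethoxy-6-methylbenzoyl]oxy}-6-methylbenzoyl]oxy}-2-[(tert-butyldimethylsilyl)oxy]-6-methylbenzoate | Cc1cc(OC(=O)c2c(C)cc(OC(=O)c3c(C)cc(OCc4ccccc4)c(OC)c3OC)cc2OCc2ccccc2)cc(O[Si](C)(C)C(C)(C)C)c1C(=O)OCc1ccccc1 | intermediate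
22 | benzyl 4-{[2-(benzyloxy)-4-{[4-(benzyloxy)-2,3-dimethoxy-6-methylbenzoyl]oxy}-6-methylbenzoyl]oxy}-2-hydroxy-6-methylbenzoate | Cc1cc(OC(=O)c2c(C)cc(OC(=O)c3c(C)cc(OCc4ccccc4)c(OC)c3OC)cc2OCc2ccccc2)cc(O)c1C(=O)OCc1ccccc1 | intermediate
23 | 4-{[2-hydroxy-4-{[4-hydroxy-2,3-dimethoxy-6-methylbenzoyl]oxy}-6-methylbenzoyl]oxy}-2-hydroxy-6-methylbenzoic acid | COc1c(O)cc(C)c(C(=O)Oc2cc(C)c(C(=O)Oc3cc(C)c(C(=O)O)c(O)c3)c(O)c2)c1OC | target

**Step count**

Total: 15 steps. Longest linear sequence: 13 steps (steps 1–9, 11, 13, 14, 15).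

**Steps most likely to fail**

Step 13 (key step). The cycloaddition of a trisubstituted, only moderately activated alkyne may be too slow at temperatures the diene tolerates. Before it is trapped, the diene may lose its silyl group through adventitious hydrolysis or scramble its oxygen pattern by a [1,5]-hydrogen shift. The fallback sets out from 13 and returns at 22, taking ring C ready-made instead of building it. The new starting material is purchased orsellinic acid F1. The carboxylate of F1 is alkylated with BnBr and KHCO3 in DMF at rt to give benzyl 2,4-dihydroxy-6-methylbenzoate F2. The non-chelated 4-OH of F2 is then acylated by acid chloride 13 with K2CO3 in acetone at rt, the 2-OH being held by the ester carbonyl, which should give 22 directly; step 15 follows unchanged.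

Step 11. C-acylation of the dienolate at C6 may compete with O-acylation, the beta-diketone so formed would quench further enolate by proton transfer, and the silyl enol ether may hydrolyse during isolation. The fallback sets out from 15 and 12 and returns at 17. Enone 15 is treated with lithium diisopropylamide, LiN(CHMe2)2, in THF at −78 °C and then with Me3SiCl to give 1-[(tert-butyldimethylsilyl)oxy]-3-[(trimethylsilyl)oxy]cyclohexa-1,3-diene F3. Acid 12 is treated with cyanuric fluoride and pyridine in CH2Cl2 to give 2-(benzyloxy)-4-{[4-(benzyloxy)-2,3-dimethoxy-6-methylbenzoyl]oxy}-6-methylbenzoyl fluoride F4. Catalytic anhydrous fluoride, Bu4N[Ph3SiF2] in THF at −20 °C → rt, removes the less hindered trimethylsilyl group of F3, and the resulting ammonium enolate is O-acylated by F4, which releases fluoride again. This is the known fluoride-catalysed O-acylation of silyl enol ethers by acyl fluorides and should give 17 without a lithium enolate or an aqueous work-up.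

Step 7. Under carbonate the aryl ester of 10, whose leaving group is a para-formyl phenoxide, may be cleaved or transferred between molecules, and alkylation of the chelated phenol may stall. The fallback sets out from 8 and returns at 11, putting the benzyl group on before the ester exists. Aldehyde 8 is allylated at the more acidic 4-OH with allyl bromide and one equivalent of K2CO3 in refluxing acetone to give 4-(allyloxy)-2-hydroxy-6-methylbenzaldehyde F5. F5 is benzylated at O2 with BnBr and K2CO3 in DMF at 60 °C to give 4-(allyloxy)-2-(benzyloxy)-6-methylbenzaldehyde F6. F6 is deallylated with catalytic Pd(PPh3)4, a zerovalent palladium complex, and K2CO3 in MeOH at rt to give 2-(benzyloxy)-4-hydroxy-6-methylbenzaldehyde F7. F7 and acid 7 are then joined as in step 6, with (CF3CO)2O in toluene by way of 9, to give 11; because F7 has a single free phenol, the site selectivity required in step 6 is no longer needed either.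

**Further compounds**

F1 | step 13 | orsellinic acid (2,4-dihydroxy-6-methylbenzoic acid, purchased) | Cc1cc(O)cc(O)c1C(=O)O
F2 | step 13 | benzyl 2,4-dihydroxy-6-methylbenzoate | Cc1cc(O)cc(O)c1C(=O)OCc1ccccc1
F3 | step 11 | 1-[(tert-butyldimethylsilyl)oxy]-3-[(trimethylsilyl)oxy]cyclohexa-1,3-diene | CC(C)(C)[Si](C)(C)OC1=CC(O[Si](C)(C)C)=CCC1
F4 | step 11 | 2-(benzyloxy)-4-{[4-(benzyloxy)-2,3-dimethoxy-6-methylbenzoyl]oxy}-6-methylbenzoyl fluoride | COc1c(OCc2ccccc2)cc(C)c(C(=O)Oc2cc(C)c(C(F)=O)c(OCc3ccccc3)c2)c1OC
F5 | step 7 | 4-(allyloxy)-2-hydroxy-6-methylbenzaldehyde | C=CCOc1cc(C)c(C=O)c(O)c1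
F6 | step 7 | 4-(allyloxy)-2-(benzyloxy)-6-methylbenzaldehyde | C=CCOc1cc(C)c(C=O)c(OCc2ccccc2)c1
F7 | step 7 | 2-(benzyloxy)-4-hydroxy-6-methylbenzaldehyde | Cc1cc(O)cc(OCc2ccccc2)c1C=O
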